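Numbering used throughout: lactone ring C1–C2(=O)–O3–C4–C5, ether ring C5–C6–O7–C8–C1, guaiacyl on C4, catechol ring on C8. The target is (1S,4S,5R,8S), cis-fused, with both aryl groups on the convex face.
Enabling feature: the ether ring C5–C6–O7–C8–C1 can be read as the C8=O7 carbonyl of protocatechualdehyde spanned by the three carbons C1–C5–C6. Carboxyl C2 sits on C1 and the one-carbon branch C4 on C5, which is the pattern of an ester-bearing trimethylenemethane added across an aldehyde.
Retrosynthetic cuts, in order: the benzyl ethers; the lactone bond C2–O3 together with the C4–aryl bond (back to a C4 aldehyde and a C2 methyl ester); the C4 oxygen (back to the C5=C4 methylene); then C1–C8 and C6–O7 in one [3+2] operation.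
Forward order: donor in two steps, ether ring first (cycloaddition), C4 raised to the aldehyde, lactone ring second (aryl addition and ring closure in one flask), debenzylation last.
Stereochemistry: C8 comes from the chiral phosphoramidite on palladium, C1 is set trans to the C8 aryl group in the same step, C5 comes from hydroboration anti to the ester, and C4 from attack on the convex face of a magnesium chelate.

Key step: step 3

Assumption: the sense of induction for this donor–aldehyde pair cannot be derived with certainty by analogy, so the phosphoramidite antipode is taken to be the one that gives (2S,3S)-7; the other antipode would give the mirror-image series.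

Step 1
Reactants: 1 (2-bromoallyl)trimethylsilane; 2 methyl glyoxylate (freshly cracked monomer)
Product: 4 methyl 2-hydroxy-3-[(trimethylsilyl)methyl]but-3-enoate (racemic), via vinylmagnesium bromide 3 (not isolated)
Conditions: Mg turnings, THF, 45 °C; then cannulated into 2 (1.5 equiv), THF, −78 °C; aq. NH4Cl
Reagents that add atoms: magnesium, [Mg] (kept only in 3)
Why: Grignard formation from the vinylic bromide followed by 1,2-addition to the formyl group, by far the most electrophilic carbonyl of 2 at −78 °C under inverse addition, is the standard way to 1-substituted 2-(silylmethyl)allyl alcohols, and the new carbinol centre may stay racemic because step 3 erases it.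

Step 2
Reactants: 4 methyl 2-hydroxy-3-[(trimethylsilyl)methyl]but-3-enoate
Product: 5 methyl 2-acetoxy-3-[(trimethylsilyl)methyl]but-3-enoate (racemic)
Conditions: Ac2O, pyridine, DMAP (cat.), CH2Cl2, 0 → 23 °C
Reagents that add atoms: acetic anhydride, CC(=O)OC(C)=O
Why: DMAP-catalysed O-acetylation of a secondary alcohol is mild enough to leave the acid-sensitive allylsilane and the methyl ester untouched, and it installs the leaving group for ionisation.

Step 3
Reactants: 5 methyl 2-acetoxy-3-[(trimethylsilyl)methyl]but-3-enoate (1.5 equiv); 6 3,4-bis(benzyloxy)benzaldehyde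
Product: 7 methyl (2S,3S)-2-[3,4-bis(benzyloxy)phenyl]-4-methylideneoxolane-3-carboxylate (aryl and ester trans)
Conditions: Pd2(dba)3·CHCl3 (2.5 mol %), BINOL-derived phosphoramidite of trans-2,5-bis(2-naphthyl)pyrrolidine (10 mol %), toluene, 0 → 23 °C
Reagents that add atoms: none
Why: Zerovalent palladium ionises the allylic acetate of both enantiomers of 5, the liberated acetate removes the silyl group, and the zwitterionic trimethylenemethane–palladium complex so formed no longer holds the carbinol stereocentre and keeps its negative charge on the ester-bearing terminus C1. C1 adds to the formyl carbon of 6 (bond C1–C8), and the alkoxide O7 then attacks one of the two equivalent CH2 termini of the cationic allylpalladium unit (bond C6–O7), a five-membered O-allylation of the 5-exo-tet kind in which the metal leaves outside the new ether ring and C5 keeps the exocyclic methylene C4. The closest known reaction type is the palladium-catalysed trimethylenemethane [3+2] cycloaddition to aromatic aldehydes, which gives 2-aryl-4-methylenetetrahydrofurans enantioselectively with phosphoramidite ligands, while cyano-, acyl- and carboxy-substituted donors are established with alkenes and imines and bond first through the substituted carbon; only their pairing with an aldehyde has to be worked out here. C8 is controlled by the chiral ligand, which decides the face of the aldehyde that meets the metal-bound nucleophile, and C1 is controlled by C8 through the ring-closing transition state that keeps ester and aryl group trans, the arrangement this acidic centre also prefers at equilibrium. The step needs regioselectivity (ester next to C8 and not on C6), secured by the charge-localising ester, and cyclisation in preference to O-silylation of the aldolate, helped by the irreversible ring closure that drains the reversible addition to the electron-rich aldehyde. Base-free conditions and a neutral work-up keep the C5=C4 bond out of conjugation with the ester.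

Step 4
Reactants: 7 methyl (2S,3S)-2-[3,4-bis(benzyloxy)phenyl]-4-methylideneoxolane-3-carboxylate
Product: 9 methyl (2S,3S,4S)-2-[3,4-bis(benzyloxy)phenyl]-4-(hydroxymethyl)oxolane-3-carboxylate, via B-alkyl-9-BBN adduct 8 (not isolated)
Conditions: 9-BBN (1.5 equiv), THF, 0 → 23 °C; then 30% H2O2, pH 7 phosphate buffer, 0 °C; extractive work-up, crude product used at once
Reagents that add atoms: hydrogen peroxide, OO; 9-borabicyclo[3.3.1]nonane, B1C2CCCC1CCC2 (boron and its ring kept only in 8)
Why: Brown hydroboration–oxidation places boron on the unhindered terminus C4, and the bulky borane should approach the methylene from the face opposite to the neighbouring C1 ester, so that hydrogen lands on C5 on the side of H1 and the CH2OH group ends up cis to the ester, as is usual for 2-substituted methylenecyclopentanes; the buffered oxidation and the use of crude 9 hold back closure to the lactone.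

Step 5
Reactants: 9 methyl (2S,3S,4S)-2-[3,4-bis(benzyloxy)phenyl]-4-(hydroxymethyl)oxolane-3-carboxylate
Product: 10 methyl (2S,3S,4R)-2-[3,4-bis(benzyloxy)phenyl]-4-formyloxolane-3-carboxylate
Conditions: Dess–Martin periodinane, pyridine, CH2Cl2, 0 °C
Reagents that add atoms: none
Why: The Dess–Martin oxidation is fast, non-aqueous and nearly neutral, so it should stop at the aldehyde, outrun lactonisation of 9 and leave the epimerisable centres C5 and C1 as they are.

Step 6
Reactants: 10 methyl (2S,3S,4R)-2-[3,4-bis(benzyloxy)phenyl]-4-formyloxolane-3-carboxylate; 11 1-(benzyloxy)-4-bromo-2-methoxybenzene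
Product: 14 (1S,4S,5R,8S)-4-[4-(benzyloxy)-3-methoxyphenyl]-8-[3,4-bis(benzyloxy)phenyl]-3,7-dioxabicyclo[3.3.0]octan-2-one, via arylmagnesium bromide 12 (not isolated), via bromomagnesium alkoxide 13 (not isolated)
Conditions: 11, Mg, THF, 50 °C (gives 12); 10, MgBr2·OEt2 (1.5 equiv), CH2Cl2, −78 °C, then 12 (1.1 equiv), −78 → 0 °C; aq. NH4Cl
Reagents that add atoms: magnesium, [Mg] (kept only in 12 and 13)
Why: Grignard 1,2-addition followed by lactonisation through intramolecular transesterification: magnesium bridging the formyl oxygen and the carbonyl oxygen of the cis ester (seven-membered chelate) holds the aldehyde in the plane of the future lactone ring, the concave face is screened by C6H2, the aryl group should therefore enter from the convex face on the side of H5 to set 4S, and the alkoxide 13 expels methoxide from the adjacent ester on warming.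

Step 7
Reactants: 14 (1S,4S,5R,8S)-4-[4-(benzyloxy)-3-methoxyphenyl]-8-[3,4-bis(benzyloxy)phenyl]-3,7-dioxabicyclo[3.3.0]octan-2-one
Product: 15 (1S,4S,5R,8S)-8-(3,4-dihydroxyphenyl)-4-(4-hydroxy-3-methoxyphenyl)-3,7-dioxabicyclo[3.3.0]octan-2-one (CNP0268159.1)
Conditions: H2 (1 atm), 10% Pd/C, EtOAc, 23 °C, stopped as soon as 14 and the partly debenzylated intermediates are consumed
Reagents that add atoms: none
Why: Catalytic hydrogenolysis cleaves the three aryl benzyl ethers far faster than the hindered secondary benzylic bonds C4–O3 and C8–O7 under neutral conditions at one atmosphere, so stopping at full debenzylation should give the target with all four stereocentres untouched.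

Compound list
1 | (2-bromoallyl)trimethylsilane | C=C(Br)C[Si](C)(C)C | starting material
2 | methyl glyoxylate | COC(=O)C=O | starting material
3 | [1-(trimethylsilylmethyl)vinyl]magnesium bromide | C=C([Mg]Br)C[Si](C)(C)C | intermediate
4 | methyl 2-hydroxy-3-[(trimethylsilyl)methyl]but-3-enoate (racemic) | COC(=O)C(O)C(=C)C[Si](C)(C)C | intermediate
5 | methyl 2-acetoxy-3-[(trimethylsilyl)methyl]but-3-enoate (racemic) | COC(=O)C(OC(C)=O)C(=C)C[Si](C)(C)C | intermediate
6 | 3,4-bis(benzyloxy)benzaldehyde | O=Cc1ccc(OCc2ccccc2)c(OCc2ccccc2)c1 | starting material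
7 | methyl (2S,3S)-2-[3,4-bis(benzyloxy)phenyl]-4-methylideneoxolane-3-carboxylate | COC(=O)[C@H]1C(=C)CO[C@@H]1c1ccc(OCc2ccccc2)c(OCc2ccccc2)c1 | intermediate
8 | methyl (2S,3S,4R)-2-[3,4-bis(benzyloxy)phenyl]-4-[(9-borabicyclo[3.3.1]nonan-9-yl)methyl]oxolane-3-carboxylate | COC(=O)[C@H]1[C@@H](CB2C3CCCC2CCC3)CO[C@@H]1c1ccc(OCc2ccccc2)c(OCc2ccccc2)c1 | intermediate
9 | methyl (2S,3S,4S)-2-[3,4-bis(benzyloxy)phenyl]-4-(hydroxymethyl)oxolane-3-carboxylate | COC(=O)[C@H]1[C@@H](CO)CO[C@@H]1c1ccc(OCc2ccccc2)c(OCc2ccccc2)c1 | intermediate
10 | methyl (2S,3S,4R)-2-[3,4-bis(benzyloxy)phenyl]-4-formyloxolane-3-carboxylate | COC(=O)[C@H]1[C@@H](C=O)CO[C@@H]1c1ccc(OCc2ccccc2)c(OCc2ccccc2)c1 | intermediate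
11 | 1-(benzyloxy)-4-bromo-2-methoxybenzene | COc1cc(Br)ccc1OCc1ccccc1 | starting material
12 | [4-(benzyloxy)-3-methoxyphenyl]magnesium bromide | COc1cc([Mg]Br)ccc1OCc1ccccc1 | intermediate
13 | bromomagnesium alkoxide of methyl (2S,3S,4R)-2-[3,4-bis(benzyloxy)phenyl]-4-{(S)-[4-(benzyloxy)-3-methoxyphenyl](hydroxy)methyl}oxolane-3-carboxylate | COC(=O)[C@H]1[C@@H]([C@H](O[Mg]Br)c2ccc(OCc3ccccc3)c(OC)c2)CO[C@@H]1c1ccc(OCc2ccccc2)c(OCc2ccccc2)c1 | intermediate
14 | (1S,4S,5R,8S)-4-[4-(benzyloxy)-3-methoxyphenyl]-8-[3,4-bis(benzyloxy)phenyl]-3,7-dioxabicyclo[3.3.0]octan-2-one | COc1cc([C@H]2OC(=O)[C@H]3[C@@H]2CO[C@@H]3c2ccc(OCc4ccccc4)c(OCc4ccccc4)c2)ccc1OCc1ccccc1 | intermediate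
15 | (1S,4S,5R,8S)-8-(3,4-dihydroxyphenyl)-4-(4-hydroxy-3-methoxyphenyl)-3,7-dioxabicyclo[3.3.0]octan-2-one | COc1cc([C@H]2OC(=O)[C@H]3[C@@H]2CO[C@@H]3c2ccc(O)c(O)c2)ccc1O | target

Total step count: 7. Longest linear sequence: 7 (steps 1 to 7, starting from 1).

Steps most likely to fail

Step 3. Several things may go wrong:
- The ester-stabilised carbanion may add only sluggishly and reversibly to the electron-rich aldehyde.
- The aldolate may be silylated instead of closing the ring.
- The ligand may induce poorly.
- The double bond may drift into conjugation with the ester.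

The fallback sets out from 6 and builds the same ester by a radical ring closure, taking the absolute configuration from a resolution. Wittig olefination of 6 with Ph3P=CHCO2Me should give methyl (E)-3-[3,4-bis(benzyloxy)phenyl]prop-2-enoate F1. N-Bromosuccinimide with propargyl alcohol in CH2Cl2 should then add bromine to C1 and the propargyloxy group to the benzylic carbon C8, giving methyl 3-[3,4-bis(benzyloxy)phenyl]-2-bromo-3-(prop-2-ynyloxy)propanoate F2. Bu3SnH and AIBN in hot toluene generate the C1 radical, whose 5-exo-dig cyclisation onto the alkyne forms C1–C5 and should give racemic trans methyl 2-[3,4-bis(benzyloxy)phenyl]-4-methylideneoxolane-3-carboxylate F3. Preparative chromatography on a chiral stationary phase removes the (2R,3R) enantiomer F4, and the route is rejoined at 7.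

Step 6. The seven-membered chelate may not hold. Attack through an open Felkin–Anh-type rotamer then lowers or reverses the facial selectivity at the formyl group, and enolisation by the Grignard reagent may erode C5.

The fallback sets out from 10 and replaces substrate control by reagent control with a much less basic nucleophile. Commercial 4-(benzyloxy)-3-methoxyphenylboronic acid and Et2Zn (toluene, 60 °C) should give [4-(benzyloxy)-3-methoxyphenyl](ethyl)zinc F5. This is added to 10 at 0 °C in the presence of 10 mol % of 3-exo-morpholinoisoborneol, using the antipode that sends the aryl group to the Re face of the formyl group (expected to be the dextrorotatory one, by analogy with its alkylzinc additions). The resulting ethylzinc alkoxide of the (S)-carbinol F6 lactonises on warming or with a trace of acid, and the route is rejoined at 14.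

Step 4. Facial selectivity of the hydroboration may be only moderate, because the C8 aryl group sits on the face that has to be attacked. The cis hydroxy ester may also lactonise before it can be oxidised.

The fallback sets out from 7 and turns the lactonisation into the purification. After the same hydroboration the borane is oxidised with NaOH/H2O2 and the crude product is stirred with catalytic TsOH. Only the cis isomer then closes, to (1S,5R,8S)-8-[3,4-bis(benzyloxy)phenyl]-3,7-dioxabicyclo[3.3.0]octan-2-one F7, while the trans isomer cannot lactonise and is removed by chromatography or crystallisation. KOH in aqueous THF opens F7 to potassium (2S,3S,4S)-2-[3,4-bis(benzyloxy)phenyl]-4-(hydroxymethyl)oxolane-3-carboxylate F8. O-Methylation of the dried salt with MeI in DMF returns to 9, which is oxidised at once as in step 5.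

Further compounds
F1 | step 3 | methyl (E)-3-[3,4-bis(benzyloxy)phenyl]prop-2-enoate | COC(=O)/C=C/c1ccc(OCc2ccccc2)c(OCc2ccccc2)c1
F2 | step 3 | methyl 3-[3,4-bis(benzyloxy)phenyl]-2-bromo-3-(prop-2-ynyloxy)propanoate (racemic, configuration at C1 irrelevant) | COC(=O)C(Br)C(OCC#C)c1ccc(OCc2ccccc2)c(OCc2ccccc2)c1
F3 | step 3 | racemic trans methyl 2-[3,4-bis(benzyloxy)phenyl]-4-methylideneoxolane-3-carboxylate | COC(=O)C1C(=C)COC1c1ccc(OCc2ccccc2)c(OCc2ccccc2)c1
F4 | step 3 | methyl (2R,3R)-2-[3,4-bis(benzyloxy)phenyl]-4-methylideneoxolane-3-carboxylate | COC(=O)[C@@H]1C(=C)CO[C@H]1c1ccc(OCc2ccccc2)c(OCc2ccccc2)c1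
F5 | step 6 | [4-(benzyloxy)-3-methoxyphenyl](ethyl)zinc | CC[Zn]c1ccc(OCc2ccccc2)c(OC)c1
F6 | step 6 | ethylzinc alkoxide of methyl (2S,3S,4R)-2-[3,4-bis(benzyloxy)phenyl]-4-{(S)-[4-(benzyloxy)-3-methoxyphenyl](hydroxy)methyl}oxolane-3-carboxylate | COC(=O)[C@H]1[C@@H]([C@H](O[Zn]CC)c2ccc(OCc3ccccc3)c(OC)c2)CO[C@@H]1c1ccc(OCc2ccccc2)c(OCc2ccccc2)c1
F7 | step 4 | (1S,5R,8S)-8-[3,4-bis(benzyloxy)phenyl]-3,7-dioxabicyclo[3.3.0]octan-2-one | C1OC(=O)[C@H]2[C@@H]1CO[C@@H]2c1ccc(OCc2ccccc2)c(OCc2ccccc2)c1
F8 | step 4 | potassium (2S,3S,4S)-2-[3,4-bis(benzyloxy)phenyl]-4-(hydroxymethyl)oxolane-3-carboxylate | [K+].[O-]C(=O)[C@H]1[C@@H](CO)CO[C@@H]1c1ccc(OCc2ccccc2)c(OCc2ccccc2)c1
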